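Z flattened out in the earlier runs at a height that grew with the D present at the start, so I lined the runs up by that amount, with Z as a fraction of the Q charged.

| setting | epsilon | eta | delta | flask |
|---|---|---|---|---|
| Q | 0.20 M | 0.20 M | 0.10 M | 0.20 M |
| D | 2.1 equiv | 3.3 equiv | 1.5 equiv | 1.50 equiv |
| remark | run made earlier | run made earlier | run made earlier |  |
| time |  |  |  | 1.0 h |

- epsilon (time / min: Z / %): 15.0: 41.8; 30.0: 60.7; 50.0: 60.3; 60.0: 58.4
- eta (time / min: Z / %): 5.00: 17.2; 12.0: 39.8; 25.0: 64.7; 60.0: 61.1
- delta (time / min: Z / %): 5.00: 15.8; 12.0: 40.7; 25.0: 51.3; 60.0: 52.7

(scatter of a reading: 1 percentage point)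

- as a solid, counted per litre of solution: Q
- at the start none of Q is in solution

- maple: doubling the dissolution coefficient of Q, all else as stated
- alder: doubling the solubility of Q, all else as stated
- elm: doubling the amount of D, all else as stated

1. how much Z there is at 1.0 h, in percent of the Q charged
2. the change that raises the amount of Z at 1.0 h, in percent of the Q charged most ("none" if none brings more than 2 percentage points) (maple / alder / elm / none)
3. amount of Z at 1.0 h, in percent of the Q charged, after elm

| run | D at start | Z at 60.0 min |
|---|---|---|
| delta | 0.150 M | 52.7% |
| epsilon | 0.420 M | 58.4% |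
| eta | 0.660 M | 61.1% |

I assumed that something competes with D for dissolved Q, so that the shortfall of Z below a ceiling goes as one over D, and I let the different Q of delta pass. Eta's shortfall is then delta's divided by 4.40. Their gap of 8.4 percentage points is therefore 77.3% of delta's shortfall, which makes that shortfall 11 points. This gives the ceiling, the fraction of the charge standing as Z with D in plenty: 63.6%.

The flask starts with 0.300 M of D, twice delta's, so I put its shortfall at half of delta's and its Z at 58.1%. Doubling D through elm gives 60.9% on the same reckoning, a gain of 2.7 points. Maple and alder add no D, so on my assumption they do not narrow the shortfall, and I chose elm.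

The weak link was eta's single reading. Epsilon in its place gives 57.1% for the flask, a gap of about the scatter of 1 point, so I kept 58.1%.

The forecast said 52% (range 47% to 58%) against my 58.1%, best elm, and 60.5% after it, since delta's stop “looks like D exhaustion”.

The flask gives 57.7%; the best change is elm, which brings 62.0%.

    Q ⇌ G, rate k1*(cs1 - [G]) while solid is left; crystals form when [G] > cs1 (solubility = 0.0940 M, k = 0.110 min⁻¹)
    G + D → Z (k = 1.70 M⁻¹ min⁻¹)
    2 G → J (k = 0.880 M⁻¹ min⁻¹)
    Z ⇌ X (K = 0.580, k = 0.120 min⁻¹)

In the flask, the exchange of Z and X relaxes, by that step alone, with a half-life of 2.12 min, shorter than the 1.0 h of the reading, which is thermodynamic control of that pair. At that time the flask holds Z 57.7% beside X 33.5%, so Z is 63.3% of the two, and that share is what I now take my ceiling to stand for.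

In the same flask with 0.380 equiv of D, one D goes into each Z or X made, so I take my ceiling of 63.6% as Z's share of that charge, which gives 24.2% of the Q as Z. That flask computes to 23.0%, with 4.4% of its D left.

(The data come from a simulation with made-up constants; noise was put on by code.)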